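**Retrosynthetic overview**
1. Target 37 ⇐ seco-diol 36 by transannular oxa-Michael addition of O2 to C8 of a butenolide, which closes the oxane and the oxocane at once; C6–Cl ⇐ allylic C6–OH by SN2.
2. Ten-membered carbocycle ⇐ intramolecular vinylogous Mukaiyama aldol (C6–C7) of an enal-butenolide; butenolide ⇐ intramolecular HWE on a glyceraldehyde-derived hydroxy ketone.
3. Cyclohexene ring (C1, C10–C14) ⇐ one-carbon ring expansion of a cyclopentanol: semipinacol shift of C10 from C14 to the epoxide carbon C1; C13=C14 and 12-OH ⇐ the C14 ketone by dehydrogenation, epoxidation and Wharton transposition.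
4. Cyclopentanol ⇐ vinyllithium (C1–C6, from but-2-ynal) + cyclopentanone (C7–C14, from 3-methylcyclopentenone by borylative aldol with (R)-glyceraldehyde acetonide).
5. Enabling feature: the quaternary C1 (Me-15) lies between ring carbon C14 (a masked carbonyl) and oxygenated C2, i.e. an α-quaternary β-oxy ketone that maps onto a 1-(oxiranyl)cyclopentanol; ring order: cyclopentane → cyclohexane → butenolide → ten-membered ring → oxane/oxocane.

Key step: step 9

Remark: locants C1–C20 follow briarane numbering (C1 = ring carbon bearing Me-15, C2 = ether CH, C8 = tertiary ether carbon, C19 = lactone C=O); the full configuration of each intermediate is fixed by its SMILES, and but-2-ynal is taken as a commercial reagent.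

Step 1
Reactants: 1 3-methylcyclopent-2-en-1-one; 2 bis(pinacolato)diboron; 3 (R)-2,2-dimethyl-1,3-dioxolane-4-carbaldehyde
Product: 6 (2S,3R)-3-hydroxy-2-{(S)-[(4R)-2,2-dimethyl-1,3-dioxolan-4-yl](hydroxy)methyl}-3-methylcyclopentan-1-one, via boron enolate 4 (not isolated), via boronate aldol 5 (not isolated)
Conditions: [Cu(MeCN)4]PF6 (5 mol%), (S,S)-QuinoxP* (6 mol%; the ligand enantiomer that gives the 11S boronate), LiOtBu (10 mol%), THF, rt; then 3, −78 °C to rt; then NaBO3·4H2O, THF/H2O, 0 °C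
Reagents that add atoms: sodium perborate tetrahydrate, O.O.O.O.[Na+].[O-]OB=O
Why: Ligand-controlled copper-boryl conjugate addition sets C11, the pinacolboron (E)-enolate 4 then adds to the aldehyde in a Zimmerman–Traxler aldol anti to the bulky boryl group (anti aldol, Felkin–Anh-matched with the (R)-aldehyde) to set C10 and C9, and perborate replaces boron by hydroxyl with retention (conjugate borylation–aldol tandem, C–B oxidation).

Step 2
Reactants: 6 diol ketone
Product: 7 (2S,3R)-2-{(S)-[(4R)-2,2-dimethyl-1,3-dioxolan-4-yl][(triethylsilyl)oxy]methyl}-3-methyl-3-[(triethylsilyl)oxy]cyclopentan-1-one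
Conditions: TESOTf (2.5 equiv), 2,6-lutidine, CH2Cl2, −78 to 0 °C
Reagents that add atoms: triethylsilyl trifluoromethanesulfonate, CC[Si](CC)(CC)OS(=O)(=O)C(F)(F)F
Why: The silyl triflate silylates both the secondary and the tertiary hydroxyl (silyl ether protection), which blocks retro-aldol and dehydration in the later organolithium step.

Step 3
Reactants: 8 3-bromo-2-(bromomethyl)prop-1-ene; 9 (4-methoxyphenyl)methanol
Product: 10 1-({[2-(bromomethyl)prop-2-en-1-yl]oxy}methyl)-4-methoxybenzene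
Conditions: NaH, THF, 0 °C to rt (8 in threefold excess)
Reagents that add atoms: none
Why: Williamson ether synthesis on an allylic dibromide, with excess dibromide suppressing double substitution.

Step 4
Reactants: 10 allylic bromide; 11 but-2-ynal
Product: 12 triethyl{[(4R)-6-{[(4-methoxybenzyl)oxy]methyl}hept-6-en-2-yn-4-yl]oxy}silane
Conditions: CrCl2 (10 mol%), (R)-N-[2-(4-isopropyl-4,5-dihydrooxazol-2-yl)-6-methylphenyl]methanesulfonamide (12 mol%; ligand enantiomer chosen for the R carbinol), Et3N (20 mol%), Mn powder, TESCl, MeCN, rt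
Reagents that add atoms: chlorotriethylsilane, CC[Si](Cl)(CC)CC
Why: Catalytic asymmetric Nozaki–Hiyama allylation in which the 2-substituted allylchromium species adds to the ynal inside the chiral ligand sphere to set C3, and TESCl releases the product from chromium as its silyl ether.

Step 5
Reactants: 12 silyl ether of the propargylic alcohol
Product: 14 triethyl{[(2E,4R)-2-iodo-6-{[(4-methoxybenzyl)oxy]methyl}hepta-2,6-dien-4-yl]oxy}silane, via alkenylzirconocene 13 (not isolated)
Conditions: Cp2Zr(H)Cl (1.6 equiv), THF, 50 °C; then I2, 0 °C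
Reagents that add atoms: iodine, II
Why: Hydrozirconation adds H and Zr syn with zirconium on the less hindered, methyl-bearing alkyne carbon after equilibration, and iodinolysis with retention gives the (E)-2-iodoalkene (the alkyne reacts faster than the 1,1-disubstituted alkene).

Step 6
Reactants: 14 vinyl iodide silyl ether
Product: 15 (2E,4R)-2-iodo-6-{[(4-methoxybenzyl)oxy]methyl}hepta-2,6-dien-4-ol
Conditions: PPTS, MeOH, 0 °C
Reagents that add atoms: none
Why: Mild acid methanolysis cleaves the secondary triethylsilyl ether and leaves the PMB ether and vinyl iodide untouched (silyl ether solvolysis).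

Step 7
Reactants: 15 iodo alcohol; 7 cyclopentanone
Product: 17 C14 tertiary carbinol (E-C1=C2 alkene; free 3-OH; 14-OH β; 9,11-bis-OTES; 7,8-acetonide; 6-OPMB), via dilithio species 16 (not isolated)
Conditions: tBuLi (3.0 equiv), Et2O, −78 °C; then 7, −78 °C; aq. NH4Cl
Reagents that add atoms: none
Why: Deprotonation and iodine–lithium exchange give the alkoxide-vinyllithium 16, which adds 1,2 to the ketone anti to the C10 side chain (organolithium addition); the new C14 centre is erased in step 9, so either epimer is usable.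

Step 8
Reactants: 17 diol
Product: 18 1,2-epoxide of 17 (epoxide oxygen syn to the 3-OH)
Conditions: VO(acac)2 (5 mol%), tBuOOH (1.2 equiv), CH2Cl2, 0 °C
Reagents that add atoms: tert-butyl hydroperoxide, CC(C)(C)OO
Why: Hydroxyl-directed vanadium-catalysed epoxidation in which A1,3 strain between C3 and the cis methyl group (Me-15) holds C3–H in the alkene plane, so oxygen is delivered to the face syn to the C3 hydroxyl and gives the threo epoxy alcohol; the allylic trisubstituted alkene reacts ahead of the homoallylic 1,1-disubstituted one.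

Step 9
Reactants: 18 epoxy diol
Product: 20 cyclohexanone (C14 ketone; quaternary C1 with Me-15; 2,3-bis-OTBS; 9,11-bis-OTES; 7,8-acetonide; 6-OPMB), via C3 silyl ether 19 (not isolated)
Conditions: TBSOTf (3 equiv), 2,6-di-tert-butyl-4-methylpyridine (3.5 equiv), CH2Cl2, −78 to −40 °C
Reagents that add atoms: tert-butyldimethylsilyl trifluoromethanesulfonate, CC(C)(C)[Si](C)(C)OS(=O)(=O)C(F)(F)F
Why: Excess silyl triflate first silylates the secondary C3 hydroxyl (19) and then activates the epoxide oxygen; the tertiary C1–O bond ionises while the anti-periplanar C14–C10 ring bond shifts from C14 to C1, and the C14 oxocarbenium loses a proton to the pyridine base, so the cyclopentanol becomes the 2,2-disubstituted cyclohexanone and the former epoxide oxygen ends as the C2 silyl ether. The closest known reaction type is the semipinacol rearrangement of 2,3-epoxy alcohols with ring expansion of 1-(oxiranyl)cycloalkanols, here in its silyl-triflate-promoted form. The six-membered ring (C1, C10, C11, C12, C13, C14) is closed by a stereospecific 1,2-alkyl shift (insertion of C1 between C14 and C10), not by an exo or endo cyclisation. C1 is formed with inversion at the epoxide carbon and retention at the migrating C10, so its configuration follows from the epoxide set in step 8; C2 keeps its oxygen unchanged; the C14 carbinol centre is erased, so both C14 epimers converge. The step needs migration of C10 rather than C13 and opening at C1 rather than C2: C10 is the more substituted ring carbon and the better migrating group, C1 is the only tertiary epoxide carbon, and the C3 silyloxy group inductively disfavours ionisation at C2.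

Step 10
Reactants: 20 cyclohexanone
Product: 21 cyclohex-2-enone (C12=C13 conjugated to the C14 ketone)
Conditions: IBX, 4-methoxypyridine N-oxide, DMSO, 30 °C
Reagents that add atoms: none
Why: IBX dehydrogenation through the only enolisable position (C13; C1 is quaternary) gives the enone (ketone α,β-dehydrogenation).

Step 11
Reactants: 21 enone
Product: 22 12α,13α-epoxy ketone
Conditions: tBuOOH, DBU, CH2Cl2, 0 °C
Reagents that add atoms: tert-butyl hydroperoxide, CC(C)(C)OO
Why: Nucleophilic (Weitz–Scheffer) epoxidation in which the peroxide anion adds to C12 from the α face, opposite the two axial β-methyl groups on C1 and C11, which fixes the C12–O configuration.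

Step 12
Reactants: 22 epoxy ketone
Product: 23 allylic alcohol (C13=C14; 12α-OH)
Conditions: N2H4·H2O, AcOH, MeOH, 0 °C to rt
Reagents that add atoms: none
Why: Wharton reaction, in which the hydrazone of the α,β-epoxy ketone fragments with loss of N2 to the transposed allylic alcohol, placing the alkene at C13=C14 and keeping the epoxide C12–O bond and its configuration.

Step 13
Reactants: 23 allylic alcohol
Product: 24 9,11,12-triol
Conditions: HF·pyridine, pyridine, THF, 0 °C
Reagents that add atoms: none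
Why: Buffered HF·pyridine cleaves the two triethylsilyl ethers much faster than the hindered secondary TBS ethers and leaves the acetonide intact (selective desilylation).

Step 14
Reactants: 24 triol
Product: 25 9,11,12-triacetate
Conditions: Ac2O, DMAP, Et3N, CH2Cl2, 40 °C
Reagents that add atoms: acetic anhydride, CC(=O)OC(C)=O
Why: DMAP-catalysed acylation acetylates the two secondary hydroxyls and, on warming, the tertiary C11 hydroxyl (esterification).

Step 15
Reactants: 25 triacetate
Product: 26 7,8-diol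
Conditions: AcOH/H2O (4:1), 40 °C
Reagents that add atoms: none
Why: Aqueous acetic acid hydrolyses the terminal isopropylidene acetal while acetates, TBS ethers and the PMB ether persist (acetal hydrolysis).

Step 16
Reactants: 26 diol; 27 2-(diethoxyphosphoryl)propanoic acid
Product: 28 7-O-[2-(diethoxyphosphoryl)propanoyl] ester (8-OH free)
Conditions: EDC·HCl, DMAP (cat.), CH2Cl2, 0 °C
Reagents that add atoms: none
Why: Carbodiimide (Steglich-type) esterification is selective for the primary C7 hydroxyl over the hindered secondary C8 hydroxyl.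

Step 17
Reactants: 28 hydroxy phosphonate ester
Product: 29 C8 ketone
Conditions: Dess–Martin periodinane, NaHCO3, CH2Cl2, 0 °C to rt
Reagents that add atoms: none
Why: Buffered Dess–Martin oxidation converts the remaining secondary alcohol into the C8 ketone without epimerising C9.

Step 18
Reactants: 29 keto phosphonate
Product: 30 butenolide (C8=C17, C7 as CH2)
Conditions: LiCl, iPr2NEt, MeCN, rt
Reagents that add atoms: none
Why: Intramolecular Horner–Wadsworth–Emmons olefination under mild LiCl/amine conditions closes the five-membered α-methyl butenolide.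

Step 19
Reactants: 30 butenolide PMB ether
Product: 31 allylic primary alcohol (C6–OH)
Conditions: DDQ, CH2Cl2/pH 7 buffer, 0 °C
Reagents that add atoms: none
Why: DDQ oxidises the PMB ether to its oxocarbenium ion, which is hydrolysed, freeing the allylic alcohol without touching silyl ethers, acetates or the butenolide (oxidative PMB cleavage).

Step 20
Reactants: 31 allylic alcohol
Product: 32 enal (C6 aldehyde on the C5 methylene unit)
Conditions: MnO2, CH2Cl2, rt
Reagents that add atoms: none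
Why: MnO2 oxidises the allylic primary alcohol chemoselectively to the 2-substituted acrolein (allylic oxidation).

Step 21
Reactants: 32 enal-butenolide
Product: 34 ten-membered aldol (6R-OH, 7R), via silyloxyfuran 33 (not isolated)
Conditions: TBSOTf (1.1 equiv), Et3N, CH2Cl2 (1 mM), −78 to 0 °C; then BF3·OEt2, −78 °C
Reagents that add atoms: none
Why: Soft enolisation gives the 2-silyloxyfuran 33, which attacks the BF3-activated aldehyde through its γ-carbon C7 (intramolecular vinylogous Mukaiyama aldol, α-carbon blocked by methyl) in a ten-membered ring closure at high dilution, with C6 and C7 set in an open transition state constrained by the trans-disubstituted cyclohexene and expected to give the 6R,7R isomer.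

Step 22
Reactants: 34 allylic alcohol
Product: 35 6S allylic chloride
Conditions: PPh3, hexachloroacetone, CH2Cl2, 0 °C
Reagents that add atoms: hexachloroacetone, ClC(Cl)(Cl)C(=O)C(Cl)(Cl)Cl
Why: Appel-type chlorination through the alkoxyphosphonium salt displaces oxygen by chloride in an SN2 reaction with inversion at C6 and without allylic transposition.

Step 23
Reactants: 35 bis-TBS ether
Product: 36 2,3-diol
Conditions: HF (48% aq.), MeCN, 0 °C to rt
Reagents that add atoms: none
Why: Aqueous HF in acetonitrile cleaves both hindered TBS ethers while the allylic chloride, acetates and butenolide are tolerated (desilylation).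

Step 24
Reactants: 36 diol
Product: 37 CNP0333938.2
Conditions: CSA (cat.), CH2Cl2, rt
Reagents that add atoms: none
Why: Acid-catalysed transannular oxa-Michael addition in which the C2 hydroxyl, held across the ten-membered ring from the butenolide β-carbon C8, adds to the only accessible face (six-membered ring closure, formally 6-exo-trig; the C3 hydroxyl would need a seven-membered ring), and kinetic ketonisation of the lactone enol on the face of the new C8–O bond, away from C9, sets C17.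

**Compound list**
1 | 3-methylcyclopent-2-en-1-one | CC1=CC(=O)CC1 | starting material
2 | bis(pinacolato)diboron | CC1(C)OB(OC1(C)C)B1OC(C)(C)C(C)(C)O1 | starting material
3 | (R)-2,2-dimethyl-1,3-dioxolane-4-carbaldehyde | CC1(C)OC[C@@H](O1)C=O | starting material
4 | pinacolboron enolate of (3S)-3-methyl-3-(pinacolboryl)cyclopentanone | C[C@@]1(B2OC(C)(C)C(C)(C)O2)CCC(OB2OC(C)(C)C(C)(C)O2)=C1 | intermediate
5 | (2R,3S)-2-{(S)-[(4R)-2,2-dimethyl-1,3-dioxolan-4-yl](hydroxy)methyl}-3-methyl-3-(4,4,5,5-tetramethyl-1,3,2-dioxaborolan-2-yl)cyclopentan-1-one | CC1(C)OC[C@@H](O1)[C@@H](O)[C@@H]2C(=O)CC[C@@]2(C)B3OC(C)(C)C(C)(C)O3 | intermediate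
6 | (2S,3R)-3-hydroxy-2-{(S)-[(4R)-2,2-dimethyl-1,3-dioxolan-4-yl](hydroxy)methyl}-3-methylcyclopentan-1-one | CC1(C)OC[C@@H](O1)[C@@H](O)[C@@H]2C(=O)CC[C@@]2(C)O | intermediate
7 | (2S,3R)-2-{(S)-[(4R)-2,2-dimethyl-1,3-dioxolan-4-yl][(triethylsilyl)oxy]methyl}-3-methyl-3-[(triethylsilyl)oxy]cyclopentan-1-one | CC1(C)OC[C@@H](O1)[C@@H](O[Si](CC)(CC)CC)[C@@H]2C(=O)CC[C@@]2(C)O[Si](CC)(CC)CC | intermediate
8 | 3-bromo-2-(bromomethyl)prop-1-ene | C=C(CBr)CBr | starting material
9 | (4-methoxyphenyl)methanol | COc1ccc(CO)cc1 | starting material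
10 | 1-({[2-(bromomethyl)prop-2-en-1-yl]oxy}methyl)-4-methoxybenzene | C=C(CBr)COCc1ccc(OC)cc1 | intermediate
11 | but-2-ynal | CC#CC=O | starting material
12 | triethyl{[(4R)-6-{[(4-methoxybenzyl)oxy]methyl}hept-6-en-2-yn-4-yl]oxy}silane | CC#C[C@H](O[Si](CC)(CC)CC)CC(=C)COCc1ccc(OC)cc1 | intermediate
13 | chlorobis(cyclopentadienyl)[(2E,4R)-6-{[(4-methoxybenzyl)oxy]methyl}-4-[(triethylsilyl)oxy]hepta-2,6-dien-2-yl]zirconium | C=C(COCc1ccc(OC)cc1)C[C@@H](O[Si](CC)(CC)CC)/C=C(\C)[Zr](Cl)(C1C=CC=C1)C1C=CC=C1 | intermediate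
14 | triethyl{[(2E,4R)-2-iodo-6-{[(4-methoxybenzyl)oxy]methyl}hepta-2,6-dien-4-yl]oxy}silane | C=C(COCc1ccc(OC)cc1)C[C@@H](O[Si](CC)(CC)CC)/C=C(\C)I | intermediate
15 | (2E,4R)-2-iodo-6-{[(4-methoxybenzyl)oxy]methyl}hepta-2,6-dien-4-ol | C=C(COCc1ccc(OC)cc1)C[C@@H](O)/C=C(\C)I | intermediate
16 | dilithio derivative of 15 (lithium alkoxide and C1 vinyllithium) | C=C(COCc1ccc(OC)cc1)C[C@@H](O[Li])/C=C(\C)[Li] | intermediate
17 | C14 tertiary carbinol (E-C1=C2; 3-OH; 14-OH β; 9,11-bis-OTES; 7,8-acetonide; 6-OPMB) | C=C(COCc1ccc(OC)cc1)C[C@@H](O)/C=C(\C)[C@@]1(O)CC[C@@](C)(O[Si](CC)(CC)CC)[C@@H]1[C@H](O[Si](CC)(CC)CC)[C@H]2COC(C)(C)O2 | intermediate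
18 | 1,2-epoxide of 17 (oxygen syn to 3-OH) | C=C(COCc1ccc(OC)cc1)C[C@@H](O)[C@@H]1O[C@@]1(C)[C@@]2(O)CC[C@@](C)(O[Si](CC)(CC)CC)[C@@H]2[C@H](O[Si](CC)(CC)CC)[C@H]3COC(C)(C)O3 | intermediate
19 | 3-O-TBS ether of epoxy alcohol 18 | C=C(COCc1ccc(OC)cc1)C[C@@H](O[Si](C)(C)C(C)(C)C)[C@@H]1O[C@@]1(C)[C@@]2(O)CC[C@@](C)(O[Si](CC)(CC)CC)[C@@H]2[C@H](O[Si](CC)(CC)CC)[C@H]3COC(C)(C)O3 | intermediate
20 | cyclohexanone (14-ketone; quaternary C1; 2,3-bis-OTBS; 9,11-bis-OTES; 7,8-acetonide; 6-OPMB) | C=C(COCc1ccc(OC)cc1)C[C@@H](O[Si](C)(C)C(C)(C)C)[C@H](O[Si](C)(C)C(C)(C)C)[C@@]1(C)C(=O)CC[C@@](C)(O[Si](CC)(CC)CC)[C@@H]1[C@H](O[Si](CC)(CC)CC)[C@H]2COC(C)(C)O2 | intermediate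
21 | 12-en-14-one (enone of 20) | C=C(COCc1ccc(OC)cc1)C[C@@H](O[Si](C)(C)C(C)(C)C)[C@H](O[Si](C)(C)C(C)(C)C)[C@@]1(C)C(=O)C=C[C@@](C)(O[Si](CC)(CC)CC)[C@@H]1[C@H](O[Si](CC)(CC)CC)[C@H]2COC(C)(C)O2 | intermediate
22 | 12α,13α-epoxy-14-ketone | C=C(COCc1ccc(OC)cc1)C[C@@H](O[Si](C)(C)C(C)(C)C)[C@H](O[Si](C)(C)C(C)(C)C)[C@@]1(C)C(=O)[C@H]3O[C@H]3[C@@](C)(O[Si](CC)(CC)CC)[C@@H]1[C@H](O[Si](CC)(CC)CC)[C@H]2COC(C)(C)O2 | intermediate
23 | 13-en-12α-ol (Wharton product) | C=C(COCc1ccc(OC)cc1)C[C@@H](O[Si](C)(C)C(C)(C)C)[C@H](O[Si](C)(C)C(C)(C)C)[C@@]1(C)C=C[C@@H](O)[C@@](C)(O[Si](CC)(CC)CC)[C@@H]1[C@H](O[Si](CC)(CC)CC)[C@H]2COC(C)(C)O2 | intermediate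
24 | 9,11,12-triol | C=C(COCc1ccc(OC)cc1)C[C@@H](O[Si](C)(C)C(C)(C)C)[C@H](O[Si](C)(C)C(C)(C)C)[C@@]1(C)C=C[C@@H](O)[C@@](C)(O)[C@@H]1[C@H](O)[C@H]2COC(C)(C)O2 | intermediate
25 | 9,11,12-triacetate | C=C(COCc1ccc(OC)cc1)C[C@@H](O[Si](C)(C)C(C)(C)C)[C@H](O[Si](C)(C)C(C)(C)C)[C@@]1(C)C=C[C@@H](OC(C)=O)[C@@](C)(OC(C)=O)[C@@H]1[C@H](OC(C)=O)[C@H]2COC(C)(C)O2 | intermediate
26 | 7,8-diol triacetate | C=C(COCc1ccc(OC)cc1)C[C@@H](O[Si](C)(C)C(C)(C)C)[C@H](O[Si](C)(C)C(C)(C)C)[C@@]1(C)C=C[C@@H](OC(C)=O)[C@@](C)(OC(C)=O)[C@@H]1[C@H](OC(C)=O)[C@H](O)CO | intermediate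
27 | 2-(diethoxyphosphoryl)propanoic acid | CCOP(=O)(OCC)C(C)C(=O)O | starting material
28 | 7-O-[2-(diethoxyphosphoryl)propanoyl] ester, 8-OH (epimers at the phosphonate carbon) | C=C(COCc1ccc(OC)cc1)C[C@@H](O[Si](C)(C)C(C)(C)C)[C@H](O[Si](C)(C)C(C)(C)C)[C@@]1(C)C=C[C@@H](OC(C)=O)[C@@](C)(OC(C)=O)[C@@H]1[C@H](OC(C)=O)[C@H](O)COC(=O)C(C)P(=O)(OCC)OCC | intermediate
29 | 8-keto phosphonate ester | C=C(COCc1ccc(OC)cc1)C[C@@H](O[Si](C)(C)C(C)(C)C)[C@H](O[Si](C)(C)C(C)(C)C)[C@@]1(C)C=C[C@@H](OC(C)=O)[C@@](C)(OC(C)=O)[C@@H]1[C@H](OC(C)=O)C(=O)COC(=O)C(C)P(=O)(OCC)OCC | intermediate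
30 | butenolide (C8=C17, Me-18, C19 lactone carbonyl, C7H2), 6-OPMB | C=C(COCc1ccc(OC)cc1)C[C@@H](O[Si](C)(C)C(C)(C)C)[C@H](O[Si](C)(C)C(C)(C)C)[C@@]1(C)C=C[C@@H](OC(C)=O)[C@@](C)(OC(C)=O)[C@@H]1[C@H](OC(C)=O)C2=C(C)C(=O)OC2 | intermediate
31 | butenolide allylic alcohol (C6–OH) | C=C(CO)C[C@@H](O[Si](C)(C)C(C)(C)C)[C@H](O[Si](C)(C)C(C)(C)C)[C@@]1(C)C=C[C@@H](OC(C)=O)[C@@](C)(OC(C)=O)[C@@H]1[C@H](OC(C)=O)C2=C(C)C(=O)OC2 | intermediate
32 | butenolide enal (C6 aldehyde) | C=C(C=O)C[C@@H](O[Si](C)(C)C(C)(C)C)[C@H](O[Si](C)(C)C(C)(C)C)[C@@]1(C)C=C[C@@H](OC(C)=O)[C@@](C)(OC(C)=O)[C@@H]1[C@H](OC(C)=O)C2=C(C)C(=O)OC2 | intermediate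
33 | 2-(tert-butyldimethylsilyloxy)furan derived from 32 | C=C(C=O)C[C@@H](O[Si](C)(C)C(C)(C)C)[C@H](O[Si](C)(C)C(C)(C)C)[C@@]1(C)C=C[C@@H](OC(C)=O)[C@@](C)(OC(C)=O)[C@@H]1[C@H](OC(C)=O)c2coc(O[Si](C)(C)C(C)(C)C)c2C | intermediate
34 | ten-membered aldol (6R-OH, 7R; C5 exocyclic methylene; 2,3-bis-OTBS) | C=C1C[C@@H](O[Si](C)(C)C(C)(C)C)[C@H](O[Si](C)(C)C(C)(C)C)[C@@]2(C)C=C[C@@H](OC(C)=O)[C@@](C)(OC(C)=O)[C@@H]2[C@H](OC(C)=O)C3=C(C)C(=O)O[C@H]3[C@@H]1O | intermediate
35 | 6S allylic chloride, 2,3-bis-OTBS | C=C1C[C@@H](O[Si](C)(C)C(C)(C)C)[C@H](O[Si](C)(C)C(C)(C)C)[C@@]2(C)C=C[C@@H](OC(C)=O)[C@@](C)(OC(C)=O)[C@@H]2[C@H](OC(C)=O)C3=C(C)C(=O)O[C@H]3[C@H]1Cl | intermediate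
36 | 6S chloride 2,3-diol (seco-ether) | C=C1C[C@@H](O)[C@H](O)[C@@]2(C)C=C[C@@H](OC(C)=O)[C@@](C)(OC(C)=O)[C@@H]2[C@H](OC(C)=O)C3=C(C)C(=O)O[C@H]3[C@H]1Cl | intermediate
37 | CNP0333938.2 | C=C1C[C@@H](O)[C@@H]2O[C@@]3([C@@H](C)C(=O)O[C@H]3[C@H]1Cl)[C@@H](OC(C)=O)[C@@H]1[C@]2(C)C=C[C@@H](OC(C)=O)[C@@]1(C)OC(C)=O | target

**Totals and risks**
Total step count: 24. Longest linear sequence: 22 steps (from 8 and 9 through steps 3–24).

Most likely to fail, in this order:

Step 21. Intermolecular aldol and oligomerisation may outrun closure of the ten-membered ring; conjugate attack at the enal methylene and poor control of the C6/C7 configurations are further hazards. The fallback sets out from 32 through 33: the silyloxyfuran is brominated at C7 with NBS (CH2Cl2, −78 °C) to give the γ-bromobutenolide F1. F1 is cyclised at high dilution with SmI2 (THF, −78 °C) in a samarium Reformatsky-type reaction, in which the metal dienolate (α-carbon blocked by methyl) adds to the aldehyde through a chelated transition state. This returns to the route at 34.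

Step 24. The conjugate addition may stall, the C3 hydroxyl may compete, C17 may protonate from the wrong face, or the allylic chloride may ionise under acid. The fallback sets out from 34 and forms the ether before the chloride: aqueous HF in MeCN removes both TBS ethers to give the triol F2, and CSA-mediated transannular oxa-Michael addition gives the hydroxy ether F3. Chemoselective chlorination of the allylic C6 hydroxyl (PPh3, hexachloroacetone, 0 °C; the hindered non-allylic C3 hydroxyl reacts much more slowly) with inversion returns to the route at 37.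

Step 22. Allylic transposition (SN2′), ion-pair return with loss of configuration, or elimination toward the γ-alkylidene butenolide may intervene. The fallback sets out from 34: Mitsunobu coupling with 2-nitrobenzenesulfonylhydrazide (PPh3, DEAD, THF, −30 °C) gives the hydrazide F4. On warming it loses sulfinate to the allylic diazene F5, which expels N2 by retro-ene with 1,3-transposition to give the C5(Me)=C6 olefin F6. Selenium-catalysed ene-type chlorination (NCS, PhSeCl cat., CH2Cl2), which puts chlorine on C6 and regenerates the exocyclic methylene, returns to the route at 35.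

Further compounds
F1 | step 21 | γ-bromobutenolide enal (C7 bromide, either epimer) | C=C(C=O)C[C@@H](O[Si](C)(C)C(C)(C)C)[C@H](O[Si](C)(C)C(C)(C)C)[C@@]1(C)C=C[C@@H](OC(C)=O)[C@@](C)(OC(C)=O)[C@@H]1[C@H](OC(C)=O)C2=C(C)C(=O)OC2Br
F2 | step 24 | ten-membered 2,3,6-triol (desilylated 34) | C=C1C[C@@H](O)[C@H](O)[C@@]2(C)C=C[C@@H](OC(C)=O)[C@@](C)(OC(C)=O)[C@@H]2[C@H](OC(C)=O)C3=C(C)C(=O)O[C@H]3[C@@H]1O
F3 | step 24 | 2,8-ether with 6R hydroxyl (6-hydroxy analogue of 37) | C=C1C[C@@H](O)[C@@H]2O[C@@]3([C@@H](C)C(=O)O[C@H]3[C@@H]1O)[C@@H](OC(C)=O)[C@@H]1[C@]2(C)C=C[C@@H](OC(C)=O)[C@@]1(C)OC(C)=O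
F4 | step 22 | C6 N-(2-nitrobenzenesulfonyl)hydrazide (inverted at C6) | C=C1C[C@@H](O[Si](C)(C)C(C)(C)C)[C@H](O[Si](C)(C)C(C)(C)C)[C@@]2(C)C=C[C@@H](OC(C)=O)[C@@](C)(OC(C)=O)[C@@H]2[C@H](OC(C)=O)C3=C(C)C(=O)O[C@H]3[C@H]1N(N)S(=O)(=O)c1ccccc1[N+](=O)[O-]
F5 | step 22 | C6 allylic diazene | C=C1C[C@@H](O[Si](C)(C)C(C)(C)C)[C@H](O[Si](C)(C)C(C)(C)C)[C@@]2(C)C=C[C@@H](OC(C)=O)[C@@](C)(OC(C)=O)[C@@H]2[C@H](OC(C)=O)C3=C(C)C(=O)O[C@H]3[C@H]1N=N
F6 | step 22 | (5Z)-C5(Me)=C6 olefin (transposed, deoxygenated 34) | C/C=1C[C@@H](O[Si](C)(C)C(C)(C)C)[C@H](O[Si](C)(C)C(C)(C)C)[C@@]2(C)C=C[C@@H](OC(C)=O)[C@@](C)(OC(C)=O)[C@@H]2[C@H](OC(C)=O)C3=C(C)C(=O)O[C@H]3\C=1
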